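Target comes slowly in the maple and cedar runs, so ask first what end it is approaching. You mix starting material with partner and second reagent, with third reagent and protic impurity also present.

| flask | starting material | partner | second reagent | third reagent | protic impurity | remark | time |
|---|---|---|---|---|---|---|---|
| maple | 5 mM | 3.5 mM | 1.1 mM | 4.5 mM | 2.5 mM | run made earlier |  |
| cedar | 5 mM | 3.5 mM | 40 mM | 4.5 mM | 2.5 mM | run made earlier |  |
| Friday's | 5.0 mM | 3.50 mM | 2.00 mM | 4.50 mM | 2.50 mM |  | 10 min |
| Monday's | 5.0 mM | 3.50 mM | 6.00 mM | 4.50 mM | 2.50 mM |  | 10 min |
| Tuesday's | 5.0 mM | 3.50 mM | 20.0 mM | 4.50 mM | 2.50 mM |  | 10 min |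
| Thursday's | 5.0 mM | 3.50 mM | 60.0 mM | 4.50 mM | 2.50 mM |  | 10 min |

- maple (time / min: target / %, starting material / %): 0.667: 0, 28.8; 1.33: 2.3, 24.4; 2.00: 2.1, 23.2; 3.00: 2.6, 21.2; 4.00: 2.9, 22.3; 5.00: 3.4, 22.1
- cedar (time / min: target / %, starting material / %): 0.250: 1.6, 0.1; 0.833: 7.1, 0; 1.33: 10.8, 0.3; 2.00: 13.6, 0.7; 3.00: 15.2, 0.6; 4.00: 17.4, 0; 5.00: 18.0, 0.8

(scatter of a reading: 0.5 percentage points)

- the numbers in the tables scatter by 0.5 percentage points (one standard deviation)
- "hardly changes" means that all values lie within two and a half points (for a concentration: within two and a half percent of the largest)

- amount of target at the end, in percent of the starting material charged for Friday's, Monday's, Tuesday's, Thursday's, in this order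
- the course of these numbers from the first flask to the last (falls, then rises / hardly changes / rises all the way / rises, then falls / falls all the way)

Take the cedar run first. Starting material reads 0.1% at 0.250 min, but target then reads 1.6% and climbs to 18.0% at 5.00 min. So in the cedar run the fate of starting material is told early, and the climb comes later.

The maple run reads 28.8% of starting material at 0.667 min, more than cedar at its first reading, so I take second reagent to attack starting material directly, in competition with partner.

My own reckoning follows. Let S be the share of starting material that partner catches, and c_B and c_D the charges of partner and second reagent. Holding both at their charge, I write S = c_B/(c_B + ρ c_D). Cedar's last target reading, set in for S as if what is caught ends as target, gives ρ = 0.399. This ρ is the capture ratio, the rate constant of starting material with second reagent over that with partner, a selectivity factor. It is a reading, and cedar's target was still climbing, 15.2% at 3.00 min and 18.0% at 5.00 min, so it sits on the high side.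

So I expect target of about 30.5% for Tuesday's and 12.8% for Thursday's. But S is the share caught, and target has still to form from it: the maple run shows 3.4% of target at 5.00 min, far less than its share of 88.9%, so at low charges of second reagent I expect target under S, and a rise before the fall.

The forecast gives 7%, 14%, 21% and 16%, rises, then falls: “Most of the intermediate is therefore lost by a faster side path”. My shares differ from it: 30.5% against 21% for Tuesday's, 12.8% against 16% for Thursday's.

The flasks give 7.70%, 34.4%, 31.6% and 14.1%, rises, then falls.

starting material + partner → intermediate A (k = 25.0 /M/s); second reagent + intermediate A → intermediate B (k = 5.64 /M/s); third reagent + intermediate B → target (k = 2.69 /M/s); starting material + second reagent → side product (k = 8.50 /M/s); second reagent + protic impurity → quenched reagent (k = 12.4 /M/s) Tuesday's ends with starting material at 0% and side product at 68.2%, and its target of 31.6% stands beside the share 30.5% reckoned from ρ. Put ρ to use on Thursday's: the share is 12.8%, and that flask holds 14.1% of target beside 85.9% of side product.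

The readings are simulated for substances that don't exist.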